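Late in a run, the bench habit is to read the yield of intermediate B off the charge of second reagent. The runs and the questions are these.

| setting | dusk | dawn | violet | amber | red |
|---|---|---|---|---|---|
| starting material | 0.050 M | 0.050 M | 0.050 M | 0.050 M | 0.050 M |
| partner | 0.90 equiv | 3.6 equiv | 1.80 equiv | 1.80 equiv | 1.80 equiv |
| second reagent | 0.80 equiv | 0.80 equiv | 0.800 equiv | 0.800 equiv | 0.800 equiv |
| solid third reagent | 1.2 equiv | 1.2 equiv | 1.20 equiv | 1.20 equiv | 1.20 equiv |
| remark | run made earlier | run made earlier |  |  |  |
| time |  |  | 30 min | 60 min | 120 min |

| run | time / min | starting material / % | intermediate B / % | intermediate A / % | product / % |
|---|---|---|---|---|---|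
| dusk | 5.00 | 59.9 | 7.1 | 33.4 | 0.4 |
| dusk | 10.0 | 43.8 | 17.0 | 39.1 | 0 |
| dusk | 15.0 | 35.1 | 26.9 | 38.0 | 0.6 |
| dusk | 20.0 | 30.0 | 34.1 | 35.7 | 0 |
| dawn | 5.00 | 9.8 | 16.9 | 73.1 | 0 |
| dawn | 10.0 | 1.5 | 32.9 | 65.3 | 0.1 |
| dawn | 15.0 | 0.8 | 43.8 | 55.3 | 0.1 |
| dawn | 20.0 | 0 | 50.6 | 48.7 | 0 |

(each reading ± 0.3 percentage points)

- solid third reagent is a solid; its amount is given per volume of the solution
- the earlier runs were read with a standard deviation of 0.3 percentage points
- candidate steps: starting material + partner -> intermediate A; second reagent + intermediate A -> intermediate B; third reagent + intermediate B -> product; solid third reagent <-> third reagent
- at the start none of the solid third reagent is in solution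

- which of these there is most of at the end, counted by the starting material in it, violet (product / starting material / intermediate A / intermediate B)
- which of these there is most of at the end, counted by the starting material in it, amber (product / starting material / intermediate A / intermediate B)
- which of these there is most of at the end, counted by the starting material in it, red (product / starting material / intermediate A / intermediate B)
- how much there is at the end of the one of these that leads, in percent of the starting material charged: violet
- how much there is at the end of the one of these that leads, in percent of the starting material charged: amber
- how much there is at the end of the one of these that leads, in percent of the starting material charged: red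

1. The rule of thumb follows one molecule. Starting material becomes intermediate A, which then needs one molecule of second reagent to pass to intermediate B. At this gate second reagent is the limiting reagent, so in violet, amber and red the charge lets 80.0% of the starting material through, and 20.0% waits as intermediate A. Product forms from intermediate B, so the two are counted together. Product in dusk and dawn reads 0.6% or below, with a scatter of 0.3 percentage points.

2. The rule says where a run ends, not when. The dawn run, with starting material down to 1.5% at 10.0 min, gives the pace. The ratio of second reagent left to intermediate A waiting reads 0.702 there and 0.595 at 20.0 min. Once starting material is used up, this ratio falls by equal factors in equal times, so these readings give 60.6 min, the tail time: the time in which the ratio falls by a factor of 2.72. Partner takes no part in this step, and dawn's charges of starting material and second reagent match those of violet, amber and red, so these three share it.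

3. The border lies near one tail time. Violet stands at 0.495 of one, amber at 0.990 and red at 1.98, so violet is reckoned from the ratio, not from the rule of thumb.

4. The first step costs a delay. Dawn's fall to 9.8% at 5.00 min gives a mean life, and with half of dawn's partner that becomes 4.31 min. Running the ratio down from 80.0% after this delay, intermediate B with product comes to 58.0% in violet, 70.6% in amber and 77.3% in red. In violet that sum is more than the 42.0% left as intermediate A.

The forecast gives intermediate B alone, below these sums : 56%, 69% and 72%, with “B still leads in all three runs”.

The simulation puts intermediate B first in violet, intermediate B in amber and intermediate B in red, at 56.4%, 68.1% and 71.0%, with product at 0.697%, 2.45% and 6.38%.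

    starting material + partner → intermediate A (k = 3.10 /M/min)
    second reagent + intermediate A → intermediate B (k = 1.70 /M/min)
    third reagent + intermediate B → product (k = 0.660 /M/min)
    solid third reagent ⇌ third reagent, rate k4*(cs4 - [third reagent]) while solid is left; crystals form when [third reagent] > cs4 (solubility = 2.20 mM, k = 0.0410 /min)

The gap of 15 points between red and violet in intermediate B has the difference in time as its main reason: violet stops at 0.495 tail times, red at 1.98. The step's pace follows concentration, so a further flask with violet's equivalents at 0.013 M has a tail time of 233 min, and 30 min is 0.129 of it. That flask holds 58.4% as intermediate A and 20.0% as intermediate B.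

The earlier runs and the new flask are simulated on assumed constants.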